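**Retrosynthetic overview**
- The target is reached by desilylation and a two-carbon Wittig homologation of a bis-silylated (2R,3R)-2,3-dihydro-1,4-benzodioxine-6-carbaldehyde.
- That aldehyde is disconnected at both C–O bonds of the dioxane: one enantioselective oxidative [4+2] annulation of 5-hydroxyvanillin (the catechol) with an (E)-para-hydroxycinnamyl silyl ether.
- The cinnamyl ether comes from 5-hydroxyvanillin again: regioselective mono-silylation, Wittig olefination, ester reduction, silylation.
- Ring order: both benzene rings are bought (same starting material). The 1,4-dioxane ring is the only ring made, in the annulation.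

The hand of the step 5 ligand that gives the (2R,3R) series is not assigned in advance; the sense of induction of a new reaction cannot be predicted, and both ligand enantiomers are equally available.

TBS = tert-butyldimethylsilyl. Benzodioxine numbering: C2 carries the CH2O group, C3 the aryl group.

**Step 1**
Reactants: 1 3,4-dihydroxy-5-methoxybenzaldehyde (5-hydroxyvanillin)
Product: 2 3-[(tert-butyldimethylsilyl)oxy]-4-hydroxy-5-methoxybenzaldehyde
Conditions: NaH (2.1 equiv), THF/DMF 5:1, 0 °C; TBSCl (1.0 equiv), −20 °C to rt; 1 M HCl quench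
Reagents that add atoms: tert-butyldimethylsilyl chloride, CC(C)(C)[Si](C)(C)Cl
Why: Regioselective O-silylation of a catechol dianion: the 3-phenoxide is not conjugated to the aldehyde and is the more nucleophilic site, and O-to-O silyl migration reinforces this because it leaves the more stabilised para-formyl phenoxide free; no stereocentre is formed.

**Step 2**
Reactants: 2 3-[(tert-butyldimethylsilyl)oxy]-4-hydroxy-5-methoxybenzaldehyde; 3 ethyl 2-(triphenylphosphoranylidene)acetate
Product: 4 ethyl (2E)-3-{3-[(tert-butyldimethylsilyl)oxy]-4-hydroxy-5-methoxyphenyl}prop-2-enoate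
Conditions: 3 (1.3 equiv), PhMe, 90 °C
Reagents that add atoms: none
Why: Wittig olefination with a stabilised ylide tolerates the free phenol and gives the (E)-cinnamate.

**Step 3**
Reactants: 4 ethyl (2E)-3-{3-[(tert-butyldimethylsilyl)oxy]-4-hydroxy-5-methoxyphenyl}prop-2-enoate
Product: 5 2-[(tert-butyldimethylsilyl)oxy]-4-[(1E)-3-hydroxyprop-1-en-1-yl]-6-methoxyphenol
Conditions: iBu2AlH (3.5 equiv), CH2Cl2, −78 to −20 °C; aq. potassium sodium tartrate
Reagents that add atoms: none
Why: iBu2AlH 1,2-reduction of the unsaturated ester (one equivalent is consumed by the phenol) gives the allylic alcohol without touching the alkene or the aryl silyl ether.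

**Step 4**
Reactants: 5 2-[(tert-butyldimethylsilyl)oxy]-4-[(1E)-3-hydroxyprop-1-en-1-yl]-6-methoxyphenol
Product: 6 2-[(tert-butyldimethylsilyl)oxy]-4-[(1E)-3-[(tert-butyldimethylsilyl)oxy]prop-1-en-1-yl]-6-methoxyphenol
Conditions: TBSCl (1.05 equiv), Et3N (1.5 equiv), DMAP (5 mol %), CH2Cl2, 0 °C
Reagents that add atoms: tert-butyldimethylsilyl chloride, CC(C)(C)[Si](C)(C)Cl
Why: Chemoselective silyl ether formation: the primary allylic alcohol reacts far faster than the phenol, which is blocked on both ortho positions; the silyl ether prevents palladium-alkoxide β-hydride elimination and allyl ionisation in step 5.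

**Step 5**
Reactants: 6 2-[(tert-butyldimethylsilyl)oxy]-4-[(1E)-3-[(tert-butyldimethylsilyl)oxy]prop-1-en-1-yl]-6-methoxyphenol; 1 3,4-dihydroxy-5-methoxybenzaldehyde
Product: 8 (2R,3R)-3-{3-[(tert-butyldimethylsilyl)oxy]-4-hydroxy-5-methoxyphenyl}-2-{[(tert-butyldimethylsilyl)oxy]methyl}-8-methoxy-2,3-dihydro-1,4-benzodioxine-6-carbaldehyde, via para-quinone methide 7 (not isolated)
Conditions: Pd(MeCN)2Cl2 (5 mol %), 4-tert-butyl-2-(quinolin-2-yl)-4,5-dihydro-1,3-oxazole (12 mol %, enantiomer that gives (2R,3R)-8), KHCO3 (0.4 equiv), 2,6-dimethyl-1,4-benzoquinone (1.2 equiv), 3 Å molecular sieves, PhMe/THF 4:1, 0 °C to rt, argon, 1 (1.2 equiv) added over 4 h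
Reagents that add atoms: none
Why: Proposed new method: an enantioselective Wacker-type oxidative [4+2] dioxygenation of the alkene relayed through a para-quinone methide. The divalent palladium–quinoline-oxazoline complex binds one face of the electron-rich (E)-alkene of 6. Under bicarbonate buffering the only phenoxide present is the para-formyl 4-O of 1 (pKa about 7.5, against about 10–11 for the other two phenols), and it attacks the carbon remote from the aryl group because this leaves an η3-benzyl palladium species; this step sets C2 and fixes the regiochemistry (4-O on the CH2O-bearing carbon). The free para-hydroxyl then expels zerovalent palladium to give quinone methide 7, and the neighbouring 3-OH closes the dioxane by 6-exo 1,6-addition with aryl and CH2OTBS trans-diequatorial; this closure is reversible through 7, so any cis isomer drains to trans without touching C2. The quinone returns palladium to the divalent state and is too weak an oxidant to convert the catechol into its ortho-quinone. The closest known reaction types are the palladium-catalysed enantioselective aerobic dialkoxylation of 2-propenylphenols through ortho-quinone methides and Wacker-type oxypalladation of β-alkylstyrenes at the non-benzylic carbon; neither has been shown with a catechol as tethered bis-nucleophile, with a para-quinone methide relay, or for a 2,3-disubstituted benzodioxane.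

**Step 6**
Reactants: 8 (2R,3R)-3-{3-[(tert-butyldimethylsilyl)oxy]-4-hydroxy-5-methoxyphenyl}-2-{[(tert-butyldimethylsilyl)oxy]methyl}-8-methoxy-2,3-dihydro-1,4-benzodioxine-6-carbaldehyde; 9 2-(triphenylphosphoranylidene)acetaldehyde
Product: 10 (2E)-3-[(2R,3R)-3-{3-[(tert-butyldimethylsilyl)oxy]-4-hydroxy-5-methoxyphenyl}-2-{[(tert-butyldimethylsilyl)oxy]methyl}-8-methoxy-2,3-dihydro-1,4-benzodioxin-6-yl]prop-2-enal
Conditions: 9 (1.2 equiv), PhMe, 80 °C
Reagents that add atoms: none
Why: Wittig two-carbon homologation with the formyl-stabilised ylide gives the (E)-enal under neutral conditions that leave the silyl ethers, the phenol and both stereocentres untouched.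

**Step 7**
Reactants: 10 (2E)-3-[(2R,3R)-3-{3-[(tert-butyldimethylsilyl)oxy]-4-hydroxy-5-methoxyphenyl}-2-{[(tert-butyldimethylsilyl)oxy]methyl}-8-methoxy-2,3-dihydro-1,4-benzodioxin-6-yl]prop-2-enal
Product: 11 (2E)-3-[(2R,3R)-3-(3,4-dihydroxy-5-methoxyphenyl)-2-(hydroxymethyl)-8-methoxy-2,3-dihydro-1,4-benzodioxin-6-yl]prop-2-enal
Conditions: HF·pyridine (excess), pyridine/THF, 0 °C to rt, argon
Reagents that add atoms: none
Why: Fluoride-driven desilylation of the aryl and primary alkyl silyl ethers under buffered, mildly acidic conditions spares the enal, the catechol and the benzylic aryl ether; C2 has no acidic hydrogen, and C3 can only equilibrate toward trans.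

**Compound list**
1 | 3,4-dihydroxy-5-methoxybenzaldehyde (5-hydroxyvanillin) | COc1cc(C=O)cc(O)c1O | starting material
2 | 3-[(tert-butyldimethylsilyl)oxy]-4-hydroxy-5-methoxybenzaldehyde | COc1cc(C=O)cc(O[Si](C)(C)C(C)(C)C)c1O | intermediate
3 | ethyl 2-(triphenylphosphoranylidene)acetate | CCOC(=O)C=P(c1ccccc1)(c1ccccc1)c1ccccc1 | starting material
4 | ethyl (2E)-3-{3-[(tert-butyldimethylsilyl)oxy]-4-hydroxy-5-methoxyphenyl}prop-2-enoate | CCOC(=O)/C=C/c1cc(OC)c(O)c(O[Si](C)(C)C(C)(C)C)c1 | intermediate
5 | 2-[(tert-butyldimethylsilyl)oxy]-4-[(1E)-3-hydroxyprop-1-en-1-yl]-6-methoxyphenol | COc1cc(/C=C/CO)cc(O[Si](C)(C)C(C)(C)C)c1O | intermediate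
6 | 2-[(tert-butyldimethylsilyl)oxy]-4-[(1E)-3-[(tert-butyldimethylsilyl)oxy]prop-1-en-1-yl]-6-methoxyphenol | COc1cc(/C=C/CO[Si](C)(C)C(C)(C)C)cc(O[Si](C)(C)C(C)(C)C)c1O | intermediate
7 | 4-[(2S)-3-[(tert-butyldimethylsilyl)oxy]-2-(4-formyl-2-hydroxy-6-methoxyphenoxy)propylidene]-2-[(tert-butyldimethylsilyl)oxy]-6-methoxycyclohexa-2,5-dien-1-one (para-quinone methide; not isolated; exocyclic C=C geometry not defined; same spatial arrangement at the aryloxy carbon as C2 of 8) | O=Cc1cc(O)c(O[C@@H](C=C2C=C(OC)C(=O)C(O[Si](C)(C)C(C)(C)C)=C2)CO[Si](C)(C)C(C)(C)C)c(OC)c1 | intermediate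
8 | (2R,3R)-3-{3-[(tert-butyldimethylsilyl)oxy]-4-hydroxy-5-methoxyphenyl}-2-{[(tert-butyldimethylsilyl)oxy]methyl}-8-methoxy-2,3-dihydro-1,4-benzodioxine-6-carbaldehyde (trans) | COc1cc([C@H]2Oc3cc(C=O)cc(OC)c3O[C@@H]2CO[Si](C)(C)C(C)(C)C)cc(O[Si](C)(C)C(C)(C)C)c1O | intermediate
9 | 2-(triphenylphosphoranylidene)acetaldehyde | O=CC=P(c1ccccc1)(c1ccccc1)c1ccccc1 | starting material
10 | (2E)-3-[(2R,3R)-3-{3-[(tert-butyldimethylsilyl)oxy]-4-hydroxy-5-methoxyphenyl}-2-{[(tert-butyldimethylsilyl)oxy]methyl}-8-methoxy-2,3-dihydro-1,4-benzodioxin-6-yl]prop-2-enal | COc1cc([C@H]2Oc3cc(/C=C/C=O)cc(OC)c3O[C@@H]2CO[Si](C)(C)C(C)(C)C)cc(O[Si](C)(C)C(C)(C)C)c1O | intermediate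
11 | (2E)-3-[(2R,3R)-3-(3,4-dihydroxy-5-methoxyphenyl)-2-(hydroxymethyl)-8-methoxy-2,3-dihydro-1,4-benzodioxin-6-yl]prop-2-enal (CNP0103768.1) | COc1cc([C@H]2Oc3cc(/C=C/C=O)cc(OC)c3O[C@@H]2CO)cc(O)c1O | target

**Step count:** 7 steps in total. Longest linear sequence: 7 steps (1 → 2 → 4 → 5 → 6 → 8 → 10 → 11); 1 is used a second time as the coupling partner in step 5.

**Steps most likely to fail**

Step 5 (the proposed new annulation). Likely failure modes are low enantioselectivity without an ortho-chelating phenol, β-hydride elimination to an aryl enol ether, catalyst sequestration by the catechol, or leakage to the regioisomer; regiochemistry would be checked by HMBC. The fallback uses known chemistry, sets out from 6 (with 1) and comes back at 8. Biomimetic oxidative cross-coupling with Ag2CO3 (2.2 equiv, PhMe/acetone, rt, dark) lets monovalent silver oxidise the hindered phenol of 6 and the catechol of 1 to radicals. β–O coupling gives the quinone methide as a racemate, that is 7 together with its mirror image, the (2R)-quinone methide F1. Ring closure then gives the trans-benzodioxane as a racemate, that is 8 together with the (2S,3S)-benzodioxane aldehyde F2. Preparative supercritical-fluid chromatography on an amylose tris(3,5-dimethylphenylcarbamate) phase separates F2 and returns 8 (at most 50 %).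

Step 6 (Wittig with the formyl ylide). The product enal can react a second time to give a dienal, and the electron-rich aldehyde is slow. The fallback sets out from 8 and comes back at 10 through an ester detour. Wittig reaction of 8 with 3 (PhMe, 90 °C) gives ethyl (2E)-3-[(2R,3R)-3-{3-[(tert-butyldimethylsilyl)oxy]-4-hydroxy-5-methoxyphenyl}-2-{[(tert-butyldimethylsilyl)oxy]methyl}-8-methoxy-2,3-dihydro-1,4-benzodioxin-6-yl]prop-2-enoate F3, which cannot over-react. iBu2AlH (CH2Cl2, −78 °C) reduces it to the allylic alcohol (2E)-3-[(2R,3R)-3-{3-[(tert-butyldimethylsilyl)oxy]-4-hydroxy-5-methoxyphenyl}-2-{[(tert-butyldimethylsilyl)oxy]methyl}-8-methoxy-2,3-dihydro-1,4-benzodioxin-6-yl]prop-2-en-1-ol F4. MnO2 (CH2Cl2, rt) oxidises only the allylic alcohol, the other primary oxygen being silylated, and gives 10.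

Step 1 (regioselective mono-silylation). Mixtures of mono- and bis-silyl ethers or loss of the silyl group on silica are possible. The fallback sets out from 1 and comes back at 2 by protecting fully and then removing one group. TBSCl (2.5 equiv) and imidazole in DMF give 3,4-bis[(tert-butyldimethylsilyl)oxy]-5-methoxybenzaldehyde F5. LiOAc (10 mol %) in DMF/H2O 50:1 at rt then cleaves the aryl silyl ether para to the aldehyde, whose phenoxide is the best leaving group. Even if the 3-O-silyl group were cleaved first, silyl migration would lead to the same phenol 2.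

**Further compounds**
F1 | step 5 | 4-[(2R)-3-[(tert-butyldimethylsilyl)oxy]-2-(4-formyl-2-hydroxy-6-methoxyphenoxy)propylidene]-2-[(tert-butyldimethylsilyl)oxy]-6-methoxycyclohexa-2,5-dien-1-one | O=Cc1cc(O)c(O[C@H](C=C2C=C(OC)C(=O)C(O[Si](C)(C)C(C)(C)C)=C2)CO[Si](C)(C)C(C)(C)C)c(OC)c1
F2 | step 5 | (2S,3S)-3-{3-[(tert-butyldimethylsilyl)oxy]-4-hydroxy-5-methoxyphenyl}-2-{[(tert-butyldimethylsilyl)oxy]methyl}-8-methoxy-2,3-dihydro-1,4-benzodioxine-6-carbaldehyde | COc1cc([C@@H]2Oc3cc(C=O)cc(OC)c3O[C@H]2CO[Si](C)(C)C(C)(C)C)cc(O[Si](C)(C)C(C)(C)C)c1O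
F3 | step 6 | ethyl (2E)-3-[(2R,3R)-3-{3-[(tert-butyldimethylsilyl)oxy]-4-hydroxy-5-methoxyphenyl}-2-{[(tert-butyldimethylsilyl)oxy]methyl}-8-methoxy-2,3-dihydro-1,4-benzodioxin-6-yl]prop-2-enoate | COc1cc([C@H]2Oc3cc(/C=C/C(=O)OCC)cc(OC)c3O[C@@H]2CO[Si](C)(C)C(C)(C)C)cc(O[Si](C)(C)C(C)(C)C)c1O
F4 | step 6 | (2E)-3-[(2R,3R)-3-{3-[(tert-butyldimethylsilyl)oxy]-4-hydroxy-5-methoxyphenyl}-2-{[(tert-butyldimethylsilyl)oxy]methyl}-8-methoxy-2,3-dihydro-1,4-benzodioxin-6-yl]prop-2-en-1-ol | COc1cc([C@H]2Oc3cc(/C=C/CO)cc(OC)c3O[C@@H]2CO[Si](C)(C)C(C)(C)C)cc(O[Si](C)(C)C(C)(C)C)c1O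
F5 | step 1 | 3,4-bis[(tert-butyldimethylsilyl)oxy]-5-methoxybenzaldehyde | COc1cc(C=O)cc(O[Si](C)(C)C(C)(C)C)c1O[Si](C)(C)C(C)(C)C
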